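**Plan**

Labdane numbering is used: ring A = C1–C5 and C10, ring B = C5–C10, C17 on C8, side chain C11–C16. The retrosynthesis first cuts C12–C13 (alkylborane plus enol tosylate), then cuts ring B at C8–C9 and C5–C6 in one [3+3] annulation of methyl acetoacetate onto a ring A keto carbonate.
Enabling feature: in ring B, C6–C7–C8 with C17 form an acetoacetate skeleton with two nucleophilic carbons (C8 and C6). C9 and C5, the two neighbours of the quaternary C10, can be an allylic carbonate carbon and a non-enolisable ketone carbon.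
Forward order: ring A is bought; C10 is made quaternary by allylation; the allyl group is oxidised to a C9 carbinol carbonate; ring B forms in the key step (C8–C9 by rhodium-catalysed allylic alkylation, C5–C6 by aldol condensation in the same flask). Then C5=C6 is reduced, the C7 oxygen is removed, C17 is reduced, and the side chain is joined by B-alkyl Suzuki–Miyaura coupling.
Stereochemistry: C10 comes from the chiral palladium catalyst; C9 from a CBS reduction, carried over with net retention in the key step; C5 from hydrogen-atom transfer anti to the C10 methyl (trans fusion); the C13=C14 geometry from an (E)-enol tosylate coupled with retention.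

Key step: step 6

Assumption: the (S)-phosphinooxazoline ligand is taken to give the (S)-allyl ketone, and the (R)-oxazaborolidine the (S)-carbinol (tert-alkyl C10 as the large group); if either sense proves opposite, the antipodal ligand or catalyst is used and nothing else changes.

**Step 1**
Reactants: 1 2,2,6-trimethylcyclohexan-1-one; 2 allyl chloroformate
Product: 3 allyl 2,6,6-trimethylcyclohex-1-en-1-yl carbonate
Conditions: LiN(SiMe3)2, THF, 0 °C; then 2, −78 → 0 °C
Reagents that add atoms: none
Why: The ketone can be enolised only towards C10, and the hard lithium enolate is acylated on oxygen by the chloroformate (enol carbonate formation).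

**Step 2**
Reactants: 3 allyl 2,6,6-trimethylcyclohex-1-en-1-yl carbonate
Product: 4 (2S)-2,6,6-trimethyl-2-(prop-2-en-1-yl)cyclohexan-1-one
Conditions: Pd2(dba)3 (2.5 mol%), (S)-4-tert-butyl-2-[2-(diphenylphosphanyl)phenyl]-4,5-dihydro-1,3-oxazole (6 mol%), THF, 25 °C
Reagents that add atoms: none
Why: In this decarboxylative asymmetric allylic alkylation (Tsuji-type) zerovalent palladium ionises the allyl carbonate, CO2 is lost and the enolate recombines with the allyl fragment inside the chiral P,N-ligand sphere, which sets the quaternary C10 stereocentre.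

**Step 3**
Reactants: 4 (2S)-2,6,6-trimethyl-2-(prop-2-en-1-yl)cyclohexan-1-one
Product: 6 (2S)-2,6,6-trimethyl-2-(prop-2-enoyl)cyclohexan-1-one, via allylic alcohol mixture 5 (not isolated)
Conditions: SeO2 (0.5 equiv), t-BuOOH (3 equiv), CH2Cl2, 25 °C; then 1,1,1-triacetoxy-1,1-dihydro-1,2-benziodoxol-3(1H)-one (DMP), CH2Cl2, 0 → 25 °C
Reagents that add atoms: selenium dioxide, O=[Se]=O; tert-butyl hydroperoxide (terminal oxidant), CC(C)(C)OO
Why: The ene reaction of SeO2 at the terminal alkene carbon followed by a [2,3]-sigmatropic shift (allylic oxidation) puts oxygen on C9, the only allylic position, and the Dess–Martin oxidation then converges both carbinol epimers on one enone, the non-enolisable ring ketone being inert to both reagents.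

**Step 4**
Reactants: 6 (2S)-2,6,6-trimethyl-2-(prop-2-enoyl)cyclohexan-1-one
Product: 7 (2S)-2-[(1S)-1-hydroxyprop-2-en-1-yl]-2,6,6-trimethylcyclohexan-1-one
Conditions: (3aR)-1-methyl-3,3-diphenyltetrahydro-1H,3H-pyrrolo[1,2-c][1,3,2]oxazaborole (20 mol%), catecholborane, toluene, −78 °C
Reagents that add atoms: none
Why: In the CBS reduction the borane bound to the chiral oxazaborolidine delivers hydride to the enone carbonyl with the tert-alkyl C10 as the large and the vinyl group as the small substituent, which sets the (S)-configured C9 carbinol by reagent control, while the far more hindered ring ketone is left.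

**Step 5**
Reactants: 7 (2S)-2-[(1S)-1-hydroxyprop-2-en-1-yl]-2,6,6-trimethylcyclohexan-1-one
Product: 8 methyl (1S)-1-[(1S)-1,3,3-trimethyl-2-oxocyclohexyl]prop-2-en-1-yl carbonate
Conditions: ClCO2Me, pyridine, 4-(dimethylamino)pyridine (cat.), CH2Cl2, 0 → 25 °C
Reagents that add atoms: methyl chloroformate, COC(Cl)=O
Why: Acylation of the secondary allylic alcohol with the chloroformate under amine catalysis (carbonate formation) avoids the alkoxide that could trigger a retro-aldol cleavage of the C9–C10 bond and leaves C9 untouched.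

**Step 6**
Reactants: 8 methyl (1S)-1-[(1S)-1,3,3-trimethyl-2-oxocyclohexyl]prop-2-en-1-yl carbonate; 9 methyl 3-oxobutanoate (methyl acetoacetate)
Product: 11 methyl (1R,8aS)-5,5,8a-trimethyl-3-oxo-1-vinyl-1,2,3,5,6,7,8,8a-octahydronaphthalene-2-carboxylate (C8 epimers and enol), via allylated keto ester 10 (not isolated)
Conditions: 9 (2.0 equiv), NaH (1.9 equiv), THF, 0 °C; RhCl(PPh3)3 (10 mol%), P(OMe)3 (40 mol%), 8, 30 °C; then MeOH, 65 °C
Reagents that add atoms: none
Why: The sodium enolate of 9 attacks the σ+π-allyl (enyl) complex of monovalent rhodium that forms from 8 by oxidative addition anti to the carbonate, at the carbon that carried the leaving group and anti to the metal, so that C8–C9 forms with net retention (double inversion) and with the branched connectivity; the methoxide set free from the leaving group then equilibrates the keto ester enolates in methanol, and the C6 enolate of the methyl ketone adds to the C5 ketone and loses water (E1cB) to give the conjugated enone as the thermodynamic sink. The closest known reaction types are the rhodium-catalysed allylic alkylation of secondary and tertiary allylic carbonates with stabilised carbanions, which conserves regio- and stereochemistry, and the aldol cyclodehydration of a Robinson or Hagemann annulation. Ring B closes in a 6-(enolendo)-exo-trig aldol addition. C9 is controlled by the C9–O stereocentre of 8 through the stereospecific substitution, C8 is not controlled and becomes trigonal in step 8, and C5 stays trigonal until step 7. The step needs substitution at the hindered internal allyl terminus and not at the terminal one, which the regiochemically and configurationally stable enyl rhodium intermediate secures, and it needs closure through C6 and not C8, which ring size secures because attack by C8 would give a four-membered ring. The ring ketone and the quaternary C10 carry no α-hydrogen, so neither self-condensation nor epimerisation can compete.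

**Step 7**
Reactants: 11 methyl (1R,8aS)-5,5,8a-trimethyl-3-oxo-1-vinyl-1,2,3,5,6,7,8,8a-octahydronaphthalene-2-carboxylate
Product: 12 methyl (1R,4aR,8aS)-5,5,8a-trimethyl-3-oxo-1-vinyldecahydronaphthalene-2-carboxylate (trans-fused; C8 epimers and enol)
Conditions: tris(2,2,6,6-tetramethylheptane-3,5-dionato)manganese, Mn(dpm)3 (10 mol%), PhSiH3 (1.5 equiv), i-PrOH, 25 °C, argon
Reagents that add atoms: none
Why: In this hydrogen-atom-transfer conjugate reduction the manganese hydride formed from the silane passes a hydrogen atom to C5 of the enone (or of its dienol) on the face away from the axial C10 methyl, which sets the trans ring fusion, and the resulting α-keto radical is reduced and protonated by isopropanol, while the unactivated vinyl group, which needs an added oxidant to turn over, should stay.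

**Step 8**
Reactants: 12 methyl (1R,4aR,8aS)-5,5,8a-trimethyl-3-oxo-1-vinyldecahydronaphthalene-2-carboxylate
Product: 13 methyl (1S,4aR,8aR)-5,5,8a-trimethyl-3-(trifluoromethylsulfonyloxy)-1-vinyl-1,4,4a,5,6,7,8,8a-octahydronaphthalene-2-carboxylate
Conditions: NaH, THF, 0 °C; PhNTf2, 0 → 25 °C
Reagents that add atoms: N-phenyl-bis(trifluoromethanesulfonimide), O=S(=O)(N(c1ccccc1)S(=O)(=O)C(F)(F)F)C(F)(F)F
Why: Deprotonation of the β-keto ester occurs only between the two carbonyl groups, so O-sulfonylation of the sodium enolate (enol triflate formation) fixes the double bond between C7 and C8.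

**Step 9**
Reactants: 13 methyl (1S,4aR,8aR)-5,5,8a-trimethyl-3-(trifluoromethylsulfonyloxy)-1-vinyl-1,4,4a,5,6,7,8,8a-octahydronaphthalene-2-carboxylate
Product: 14 methyl (1S,4aR,8aR)-5,5,8a-trimethyl-1-vinyl-1,4,4a,5,6,7,8,8a-octahydronaphthalene-2-carboxylate
Conditions: Pd(OAc)2 (5 mol%), PPh3 (10 mol%), HCO2H, Et3N, DMF, 40 °C
Reagents that add atoms: none
Why: Oxidative addition of the vinyl triflate to zerovalent palladium, exchange with formate, loss of CO2 and reductive elimination (palladium-catalysed formate reduction of an enol triflate) replace the C7 oxygen by hydrogen and leave the C7=C8 bond in conjugation with the ester.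

**Step 10**
Reactants: 14 methyl (1S,4aR,8aR)-5,5,8a-trimethyl-1-vinyl-1,4,4a,5,6,7,8,8a-octahydronaphthalene-2-carboxylate
Product: 15 [(1S,4aR,8aR)-5,5,8a-trimethyl-1-vinyl-1,4,4a,5,6,7,8,8a-octahydronaphthalen-2-yl]methanol
Conditions: i-Bu2AlH (2.5 equiv), CH2Cl2, −78 °C; aqueous potassium sodium tartrate
Reagents that add atoms: none
Why: Two hydride transfers from the aluminium hydride reduce the conjugated ester in a 1,2-sense to the allylic alcohol (i-Bu2AlH ester reduction) without touching either alkene.

**Step 11**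
Reactants: 16 tert-butyl 4-chloro-3-oxobutanoate
Product: 17 tert-butyl 4-acetoxy-3-oxobutanoate
Conditions: KOAc, AcOH (cat.), DMF, 25 °C
Reagents that add atoms: potassium acetate, CC(=O)[O-].[K+]
Why: The α-chloro ketone is an activated SN2 electrophile, so acetate displaces chloride at C16 under buffered conditions.

**Step 12**
Reactants: 17 tert-butyl 4-acetoxy-3-oxobutanoate
Product: 18 tert-butyl (2E)-4-acetoxy-3-(4-methylphenylsulfonyloxy)but-2-enoate
Conditions: TsCl, N-methylimidazole, Et3N, CH2Cl2, 0 °C
Reagents that add atoms: 4-methylbenzenesulfonyl chloride, Cc1ccc(cc1)S(Cl)(=O)=O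
Why: Sulfonylation of the non-chelated ammonium enolate by the N-sulfonylimidazolium salt (stereoselective enol tosylation of a β-keto ester) should give the (E)-enol tosylate, in which the leaving group is trans and the acetoxymethyl group cis to the ester, without the aqueous base that would cleave the acetate.

**Step 13**
Reactants: 15 [(1S,4aR,8aR)-5,5,8a-trimethyl-1-vinyl-1,4,4a,5,6,7,8,8a-octahydronaphthalen-2-yl]methanol; 18 tert-butyl (2E)-4-acetoxy-3-(4-methylphenylsulfonyloxy)but-2-enoate
Product: 20 tert-butyl (2Z)-4-acetoxy-3-{2-[(1S,4aR,8aR)-2-(hydroxymethyl)-5,5,8a-trimethyl-1,4,4a,5,6,7,8,8a-octahydronaphthalen-1-yl]ethyl}but-2-enoate, via B-alkyl-9-BBN adduct 19 (not isolated)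
Conditions: 9-BBN (2.5 equiv), THF, 0 → 25 °C; then 18, Pd(OAc)2 (5 mol%), dicyclohexyl(2′,6′-dimethoxybiphenyl-2-yl)phosphane (10 mol%), K3PO4 (3 equiv), H2O, THF, 40 °C
Reagents that add atoms: none
Why: 9-BBN first masks the hydroxyl as a borinate and then hydroborates only the monosubstituted alkene at its terminal carbon, and the B-alkyl Suzuki–Miyaura coupling with the enol tosylate proceeds with retention at the alkenyl carbon, which joins C12 to C13 and fixes the C13=C14 geometry of the target.

**Step 14**
Reactants: 20 tert-butyl (2Z)-4-acetoxy-3-{2-[(1S,4aR,8aR)-2-(hydroxymethyl)-5,5,8a-trimethyl-1,4,4a,5,6,7,8,8a-octahydronaphthalen-1-yl]ethyl}but-2-enoate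
Product: 22 (2Z)-4-acetoxy-3-{2-[(1S,4aR,8aR)-2-(hydroxymethyl)-5,5,8a-trimethyl-1,4,4a,5,6,7,8,8a-octahydronaphthalen-1-yl]ethyl}but-2-enoic acid, via bis(trimethylsilyl) derivative 21 (not isolated)
Conditions: Me3SiOTf (4 equiv), 2,6-lutidine (6 equiv), CH2Cl2, 0 °C; then aqueous citric acid, THF, 0 °C
Reagents that add atoms: none
Why: The silyl triflate silylates the ester carbonyl and expels 2-methylpropene (tert-butyl ester cleavage under buffered conditions) and also silylates the hydroxyl, and the mild acidic work-up hydrolyses the silyl ester and silyl ether without lactonisation or loss of the allylic acetate.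

**Compound list**

1 | 2,2,6-trimethylcyclohexan-1-one | CC1CCCC(C)(C)C1=O | starting material
2 | allyl chloroformate | C=CCOC(Cl)=O | starting material
3 | allyl 2,6,6-trimethylcyclohex-1-en-1-yl carbonate | C=CCOC(=O)OC1=C(C)CCCC1(C)C | intermediate
4 | (2S)-2,6,6-trimethyl-2-(prop-2-en-1-yl)cyclohexan-1-one | C=CC[C@]1(C)CCCC(C)(C)C1=O | intermediate
5 | (2S)-2-(1-hydroxyprop-2-en-1-yl)-2,6,6-trimethylcyclohexan-1-one, both C9 epimers | C=CC(O)[C@]1(C)CCCC(C)(C)C1=O | intermediate (not isolated)
6 | (2S)-2,6,6-trimethyl-2-(prop-2-enoyl)cyclohexan-1-one | C=CC(=O)[C@]1(C)CCCC(C)(C)C1=O | intermediate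
7 | (2S)-2-[(1S)-1-hydroxyprop-2-en-1-yl]-2,6,6-trimethylcyclohexan-1-one | O[C@@H](C=C)[C@]1(C)CCCC(C)(C)C1=O | intermediate
8 | methyl (1S)-1-[(1S)-1,3,3-trimethyl-2-oxocyclohexyl]prop-2-en-1-yl carbonate | COC(=O)O[C@@H](C=C)[C@]1(C)CCCC(C)(C)C1=O | intermediate
9 | methyl 3-oxobutanoate | COC(=O)CC(C)=O | starting material
10 | methyl (3R)-2-acetyl-3-[(1S)-1,3,3-trimethyl-2-oxocyclohexyl]pent-4-enoate, C8 epimers | COC(=O)C(C(C)=O)[C@@H](C=C)[C@]1(C)CCCC(C)(C)C1=O | intermediate (not isolated)
11 | methyl (1R,8aS)-5,5,8a-trimethyl-3-oxo-1-vinyl-1,2,3,5,6,7,8,8a-octahydronaphthalene-2-carboxylate, C8 epimers and enol | C=C[C@@H]1C(C(=O)OC)C(=O)C=C2C(C)(C)CCC[C@@]12C | intermediate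
12 | methyl (1R,4aR,8aS)-5,5,8a-trimethyl-3-oxo-1-vinyldecahydronaphthalene-2-carboxylate, trans-fused, C8 epimers and enol | C=C[C@@H]1C(C(=O)OC)C(=O)C[C@@H]2C(C)(C)CCC[C@@]12C | intermediate
13 | methyl (1S,4aR,8aR)-5,5,8a-trimethyl-3-(trifluoromethylsulfonyloxy)-1-vinyl-1,4,4a,5,6,7,8,8a-octahydronaphthalene-2-carboxylate | C=C[C@@H]1C(C(=O)OC)=C(OS(=O)(=O)C(F)(F)F)C[C@@H]2C(C)(C)CCC[C@@]12C | intermediate
14 | methyl (1S,4aR,8aR)-5,5,8a-trimethyl-1-vinyl-1,4,4a,5,6,7,8,8a-octahydronaphthalene-2-carboxylate | C=C[C@@H]1C(C(=O)OC)=CC[C@@H]2C(C)(C)CCC[C@@]12C | intermediate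
15 | [(1S,4aR,8aR)-5,5,8a-trimethyl-1-vinyl-1,4,4a,5,6,7,8,8a-octahydronaphthalen-2-yl]methanol | C=C[C@@H]1C(CO)=CC[C@@H]2C(C)(C)CCC[C@@]12C | intermediate
16 | tert-butyl 4-chloro-3-oxobutanoate | CC(C)(C)OC(=O)CC(=O)CCl | starting material
17 | tert-butyl 4-acetoxy-3-oxobutanoate | CC(=O)OCC(=O)CC(=O)OC(C)(C)C | intermediate
18 | tert-butyl (2E)-4-acetoxy-3-(4-methylphenylsulfonyloxy)but-2-enoate | CC(=O)OC/C(=C\C(=O)OC(C)(C)C)OS(=O)(=O)c1ccc(C)cc1 | intermediate
19 | O-(9-borabicyclo[3.3.1]nonan-9-yl) borinate of 15 carrying a 2-(9-borabicyclo[3.3.1]nonan-9-yl)ethyl group on C9, stereocentres as in 15 | C(CB3C4CCCC3CCC4)[C@@H]1C(COB3C4CCCC3CCC4)=CC[C@@H]2C(C)(C)CCC[C@@]12C | intermediate (not isolated)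
20 | tert-butyl (2Z)-4-acetoxy-3-{2-[(1S,4aR,8aR)-2-(hydroxymethyl)-5,5,8a-trimethyl-1,4,4a,5,6,7,8,8a-octahydronaphthalen-1-yl]ethyl}but-2-enoate | CC(=O)OC/C(=C\C(=O)OC(C)(C)C)CC[C@@H]1C(CO)=CC[C@@H]2C(C)(C)CCC[C@@]12C | intermediate
21 | trimethylsilyl ester and O17-trimethylsilyl ether of 22, stereochemistry as in 20 | CC(=O)OC/C(=C\C(=O)O[Si](C)(C)C)CC[C@@H]1C(CO[Si](C)(C)C)=CC[C@@H]2C(C)(C)CCC[C@@]12C | intermediate (not isolated)
22 | (2Z)-4-acetoxy-3-{2-[(1S,4aR,8aR)-2-(hydroxymethyl)-5,5,8a-trimethyl-1,4,4a,5,6,7,8,8a-octahydronaphthalen-1-yl]ethyl}but-2-enoic acid | CC(=O)OC/C(=C\C(=O)O)CC[C@@H]1C(CO)=CC[C@@H]2C(C)(C)CCC[C@@]12C | target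

**Count and risks**

Total step count: 14. Longest linear sequence: 12 (steps 1–10, 13 and 14; steps 11 and 12 make the side-chain fragment).

Steps most likely to fail:

1. Step 6. The enolate may attack the unhindered allyl terminus if the hindered rhodium allyl species equilibrates, oxidative addition at the neopentylic carbonate may stall, and the aldol closure on the congested C5 ketone may lag. The fallback forms C8–C9 by a sigmatropic shift, which is insensitive to hindrance, at the price of losing reagent control at C9. It sets out from 8. Pd(PPh3)4 with AcOH and Et3N in THF moves the oxygen to the unhindered terminus and should give (2E)-3-[(1S)-1,3,3-trimethyl-2-oxocyclohexyl]prop-2-en-1-yl acetate F1. K2CO3 in MeOH frees (2S)-2-[(1E)-3-hydroxyprop-1-en-1-yl]-2,6,6-trimethylcyclohexan-1-one F2. Heating F2 with methyl (E)-3-methoxybut-2-enoate and catalytic propanoic acid in xylene (140 → 170 °C, MeOH distilled off) forms the allyl enol ether methyl (2E)-3-{[(2E)-3-[(1S)-1,3,3-trimethyl-2-oxocyclohexyl]prop-2-en-1-yl]oxy}but-2-enoate F3, which is not isolated and undergoes Claisen rearrangement to 10 together with its C9 epimer, methyl (3S)-2-acetyl-3-[(1S)-1,3,3-trimethyl-2-oxocyclohexyl]pent-4-enoate F4. F4 is removed by chromatography, and NaOMe in MeOH at 65 °C closes 10 to 11, where the route is rejoined.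

2. Step 7. Hydrogen-atom transfer may show poor facial selectivity at C5 (cis-fused isomer) or also reduce the vinyl group. The fallback uses a dissolving metal after the C7 oxygen has been removed and sets out from 11. NaH and PhNTf2 give the dienyl triflate methyl (1S,8aS)-5,5,8a-trimethyl-3-(trifluoromethylsulfonyloxy)-1-vinyl-1,5,6,7,8,8a-hexahydronaphthalene-2-carboxylate F5. Pd(OAc)2, PPh3, HCO2H and Et3N reduce it to the dienoate methyl (1S,8aS)-5,5,8a-trimethyl-1-vinyl-1,5,6,7,8,8a-hexahydronaphthalene-2-carboxylate F6. Li in NH3/THF with t-BuOH at −78 °C (1,6-reduction with axial protonation at C5, trans fusion expected) gives the β,γ-unsaturated ester methyl (1R,4aR,8aS)-5,5,8a-trimethyl-1-vinyl-1,2,4a,5,6,7,8,8a-octahydronaphthalene-2-carboxylate F7. NaOMe in MeOH moves the double bond into conjugation and rejoins the route at 14.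

3. Step 3. The ene reaction of SeO2 with a monosubstituted olefin flanked by a quaternary carbon may be slow, and over-oxidation may lower the return. The fallback builds the C9 carbinol by carbonyl addition and sets out from 4. PdCl2(MeCN)2 in toluene at 60 °C isomerises the allyl group to give (2S)-2,6,6-trimethyl-2-[(1E)-prop-1-en-1-yl]cyclohexan-1-one F8. Ozonolysis (O3, CH2Cl2/MeOH, −78 °C; Me2S) gives (1S)-1,3,3-trimethyl-2-oxocyclohexane-1-carbaldehyde F9. Vinylmagnesium bromide in THF at −78 °C adds to the aldehyde only and gives 5, which is oxidised to 6 as in step 3.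

**Further compounds**

F1 | step 6 | (2E)-3-[(1S)-1,3,3-trimethyl-2-oxocyclohexyl]prop-2-en-1-yl acetate | CC(=O)OC/C=C/[C@]1(C)CCCC(C)(C)C1=O
F2 | step 6 | (2S)-2-[(1E)-3-hydroxyprop-1-en-1-yl]-2,6,6-trimethylcyclohexan-1-one | OC/C=C/[C@]1(C)CCCC(C)(C)C1=O
F3 | step 6 | methyl (2E)-3-{[(2E)-3-[(1S)-1,3,3-trimethyl-2-oxocyclohexyl]prop-2-en-1-yl]oxy}but-2-enoate | COC(=O)/C=C(\C)OC/C=C/[C@]1(C)CCCC(C)(C)C1=O
F4 | step 6 | methyl (3S)-2-acetyl-3-[(1S)-1,3,3-trimethyl-2-oxocyclohexyl]pent-4-enoate | COC(=O)C(C(C)=O)[C@H](C=C)[C@]1(C)CCCC(C)(C)C1=O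
F5 | step 7 | methyl (1S,8aS)-5,5,8a-trimethyl-3-(trifluoromethylsulfonyloxy)-1-vinyl-1,5,6,7,8,8a-hexahydronaphthalene-2-carboxylate | C=C[C@@H]1C(C(=O)OC)=C(OS(=O)(=O)C(F)(F)F)C=C2C(C)(C)CCC[C@@]12C
F6 | step 7 | methyl (1S,8aS)-5,5,8a-trimethyl-1-vinyl-1,5,6,7,8,8a-hexahydronaphthalene-2-carboxylate | C=C[C@@H]1C(C(=O)OC)=CC=C2C(C)(C)CCC[C@@]12C
F7 | step 7 | methyl (1R,4aR,8aS)-5,5,8a-trimethyl-1-vinyl-1,2,4a,5,6,7,8,8a-octahydronaphthalene-2-carboxylate | C=C[C@@H]1C(C(=O)OC)C=C[C@@H]2C(C)(C)CCC[C@@]12C
F8 | step 3 | (2S)-2,6,6-trimethyl-2-[(1E)-prop-1-en-1-yl]cyclohexan-1-one | C/C=C/[C@]1(C)CCCC(C)(C)C1=O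
F9 | step 3 | (1S)-1,3,3-trimethyl-2-oxocyclohexane-1-carbaldehyde | O=C[C@]1(C)CCCC(C)(C)C1=O
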